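A small charge of catalyst, 25.0 mM, meets 18 mM of added ligand in this flask.

substrate 1.0 M; gas phase 76 mM (held); catalyst 2.5 mol%; added ligand 18 mM; time 25 s

    substrate + dissolved gas + catalyst → catalyst + target (k1 = 20 /M²/s)
    catalyst + added ligand ⇌ idle complex, settled at all times (K2 = 57 /M)
    substrate ⇌ dormant form (K3 = 0.59, k3 = 0.0072 /s)
    gas phase ⇌ dissolved gas, rate k4*(csat - [dissolved gas]) (k4 = 2.0 /s, csat = 76 mM)
    target + catalyst ⇌ isomer of the product + catalyst, rate k5*[catalyst]*[target] forward; the back reaction follows from the equilibrium constant (K5 = 1.2, k5 = 0.59 /M/s)

- at the start none of the gas is dissolved
- run time (flask): 25 s

- amount of target at 25 s, in percent of the substrate charged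
- concentration of dissolved gas in solution at 12 s, in percent of saturation
- the change that raises the amount of target at 25 s, in percent of the substrate charged most ("none" if none brings more than 2 percentage points) (red / teal / green / none)
- amount of target at 25 s, in percent of the substrate charged, after green

- red: doubling the amount of catalyst, all else as stated
- teal: doubling the saturation concentration of gas phase, all else as stated
- green: doubling the transfer coefficient of step 4, all else as stated

Start with the balance of the catalyst, which step one gives back: its charge is free catalyst F plus idle complex, and the idle complex also draws on the ligand. Solving that balance at equilibrium gives 16.3 mM of free catalyst, the part of the charge not held as idle complex, which is 65.2% of the charge.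

Transfer, 2.0 /s, is faster than the drain on the gas, so you may equate supply and use. Dissolved gas then stands at a share g of saturation, 86.0% with fresh substrate. By 12 s, with the substrate thinner, I reckon 89.6%.

The working constant W, a pseudo-first-order constant, is the rate constant of step one times F, saturation and g, giving 0.0213 /s. Substrate also leaks to dormant form at 0.0072 /s, and target turns to isomer at 0.00963 /s. Two consecutive first-order losses give 33.4% target.

Green, the doubled transfer coefficient, raises that to 35.3% in my reckoning. Red, the doubled catalyst, gives F = 37.7 mM and W = 0.0416 /s, close to the 0.0427 /s of teal, the doubled saturation concentration. But red speeds the isomer loss to 0.0223 /s, so I choose teal.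

The forecast says 34.5%, 89.5%, teal and 36.2%, holding of the gas that “transfer outpaces consumption”, and its target stands above mine.

The flask gives 34.6%, 89.4%, teal and 36.3%, with gains of 15 percentage points for red, 21 points for teal and 1.7 points for green.

In this flask the half-life of substrate by step one, 32 s at 8.93 s, is longer than the run, and the half-life of target by the forward step to isomer, 72 s at 25.0 s, is longer still. At 25.0 s this flask holds 50.0% substrate beside 34.6% target, and free catalyst reads 65.3% of its charge. With 10 mol% of catalyst, the same balance gives 85.1 mM free, 85.1% of that charge. That neighbouring flask reads 85.1% free catalyst, with 52.2% target and 34.1% isomer at 25.0 s.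

The constants used here are made up; the run is a simulation.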